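**Retrosynthetic overview**

1. Atom labels: ring C1 (C=O), C2 (carries C7, the CH2OH carbon), C3 (=CH), C4 (O‑angelate), C5 (isopropyl, central carbon C8), C6 (O‑tiglate). The strategy rests on the isopropyl‑bearing C5 standing next to the C6 carbinol in the single six‑membered ring: this pair is the retron of a type 1 carbonyl‑ene reaction, so the C5–C6 bond is cut to a C6 aldehyde and a C5=C8 dimethyl alkene.
2. In that closure allylic 1,3‑strain should place the C4 oxygen trans to the new C5 substituent. C4 is therefore carried in the configuration opposite to the target and inverted when the angelate is introduced (Mitsunobu); O6 takes the tiglate with retention.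
3. After ring closure: isopropenyl to isopropyl, C6 tiglate, C4 angelate, C1 carbinol to enone, C7 desilylation.
4. Before ring closure: a (Z)‑alkenyl iodide (from an (S)‑propargylic alcohol by hydroxyl‑directed hydroalumination and iodination) and ethyl glyoxylate give the C1–C2 bond; the propargylic alcohol comes from prenal, a propargyl silyl ether and a Noyori transfer hydrogenation.

Key step: step 10

Remark: step 7 forms C1 without control; both C1 epimers are carried together (C1 undefined in the SMILES, RS in the names) because C1 becomes the ketone in step 16. Cyclic intermediates are named with the target ring numbering given above.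

**Route**

Step 1
Reactants: 1 prop-2-yn-1-ol
Product: 2 tert-butyl(diphenyl)(prop-2-yn-1-yloxy)silane
Conditions: t-BuPh2SiCl, imidazole, DMF, 0 °C to rt
Reagents that add atoms: tert-butyl(chloro)diphenylsilane, CC(C)(C)[Si](Cl)(c1ccccc1)c1ccccc1
Why: Imidazole-promoted silylation of a primary alcohol; the TBDPS ether is chosen because it must outlast every later step and leave last.

Step 2
Reactants: 2 tert-butyl(diphenyl)(prop-2-yn-1-yloxy)silane; 3 3-methylbut-2-enal
Product: 5 rac-1-(tert-butyldiphenylsilyloxy)-6-methylhept-5-en-2-yn-4-ol, via lithium acetylide 4 (not isolated)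
Conditions: n-BuLi, THF, −78 °C; then 3, −78 to 0 °C; aq NH4Cl
Reagents that add atoms: none
Why: 1,2-Addition of a lithium acetylide to an enal whose β,β-disubstitution disfavours conjugate addition; the racemic carbinol centre is erased in step 3.

Step 3
Reactants: 5 rac-1-(tert-butyldiphenylsilyloxy)-6-methylhept-5-en-2-yn-4-ol
Product: 6 1-(tert-butyldiphenylsilyloxy)-6-methylhept-5-en-2-yn-4-one
Conditions: MnO2 (activated, excess), CH2Cl2, rt
Reagents that add atoms: none
Why: MnO2 oxidation of an alcohol that is both allylic and propargylic, under neutral conditions that should not isomerise the ynone.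

Step 4
Reactants: 6 1-(tert-butyldiphenylsilyloxy)-6-methylhept-5-en-2-yn-4-one
Product: 7 (S)-1-(tert-butyldiphenylsilyloxy)-6-methylhept-5-en-2-yn-4-ol
Conditions: Ru[(S,S)-TsNCHPhCHPhNH](p-cymene) (2 mol %), i-PrOH, rt
Reagents that add atoms: none
Why: Noyori asymmetric transfer hydrogenation of an alkynyl ketone, in which the alkynyl group takes the site an aryl group occupies with acetophenone, so the (S,S) catalyst should give the (S) carbinol (the future C4; O > alkynyl > alkenyl) while the hindered β,β-dimethyl enone C=C and the C≡C bond are not reduced.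

Step 5
Reactants: 7 (S)-1-(tert-butyldiphenylsilyloxy)-6-methylhept-5-en-2-yn-4-ol
Product: 9 (2Z,4S)-1-(tert-butyldiphenylsilyloxy)-2-iodo-6-methylhepta-2,5-dien-4-ol, via cyclic alkenylalanate 8 (not isolated)
Conditions: NaAlH2(OCH2CH2OMe)2, THF, 0 °C; EtOAc; then I2, THF, −78 to 0 °C
Reagents that add atoms: iodine, II
Why: Hydroxyl-directed trans-hydroalumination of a propargylic alcohol delivers hydride to C3 and aluminium to C2 in a five-membered alanate, and iododealumination with retention gives the (Z)-iodide with iodine cis to C4; keeping the mixture at or below 0 °C should prevent the alanate from expelling the C7 silyloxide to form an allene.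

Step 6
Reactants: 9 (2Z,4S)-1-(tert-butyldiphenylsilyloxy)-2-iodo-6-methylhepta-2,5-dien-4-ol
Product: 10 tert-butyl{[(2Z,4S)-2-iodo-4-(4-methoxybenzyloxy)-6-methylhepta-2,5-dien-1-yl]oxy}diphenylsilane
Conditions: NaH, 4-MeOC6H4CH2Cl, n-Bu4NI (cat.), THF–DMF, 0 °C
Reagents that add atoms: 4-methoxybenzyl chloride, COc1ccc(CCl)cc1
Why: Williamson etherification under basic conditions, preferred to acid-catalysed imidate benzylation because the doubly allylic carbinol ionises easily; the low temperature should avoid dehydroiodination.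

Step 7
Reactants: 10 tert-butyl{[(2Z,4S)-2-iodo-4-(4-methoxybenzyloxy)-6-methylhepta-2,5-dien-1-yl]oxy}diphenylsilane; 11 ethyl glyoxylate
Product: 13 ethyl (2RS,3Z,5S)-3-[(tert-butyldiphenylsilyloxy)methyl]-2-hydroxy-5-(4-methoxybenzyloxy)-7-methylocta-3,6-dienoate, via alkenylmagnesium chloride 12 (not isolated)
Conditions: i-PrMgCl·LiCl, THF, −20 to 0 °C; then added to freshly distilled 11 (3 equiv), THF, −78 °C; aq NH4Cl
Reagents that add atoms: none
Why: Iodine–magnesium exchange of an alkenyl iodide (assisted by the cis C4 ether oxygen) keeps the alkene geometry, and the alkenylmagnesium adds to the aldehyde carbonyl of the glyoxylate far faster than to its ester at −78 °C, forming C1–C2 with C1 cis to C4; C1 is formed without control.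

Step 8
Reactants: 13 ethyl (2RS,3Z,5S)-3-[(tert-butyldiphenylsilyloxy)methyl]-2-hydroxy-5-(4-methoxybenzyloxy)-7-methylocta-3,6-dienoate
Product: 14 ethyl (2RS,3Z,5S)-3-[(tert-butyldiphenylsilyloxy)methyl]-5-(4-methoxybenzyloxy)-7-methyl-2-(triethylsilyloxy)octa-3,6-dienoate
Conditions: Et3SiCl, imidazole, DMAP (cat.), CH2Cl2, 0 °C
Reagents that add atoms: chlorotriethylsilane, CC[Si](Cl)(CC)CC
Why: Silylation of a secondary alcohol; TES is chosen so that O1 can later be freed in the presence of the primary TBDPS ether.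

Step 9
Reactants: 14 ethyl (2RS,3Z,5S)-3-[(tert-butyldiphenylsilyloxy)methyl]-5-(4-methoxybenzyloxy)-7-methyl-2-(triethylsilyloxy)octa-3,6-dienoate
Product: 16 (2RS,3Z,5S)-3-[(tert-butyldiphenylsilyloxy)methyl]-5-(4-methoxybenzyloxy)-7-methyl-2-(triethylsilyloxy)octa-3,6-dienal, via aluminium hemiacetal 15 (not isolated)
Conditions: i-Bu2AlH, CH2Cl2, −78 °C; MeOH, then aq KNaC4H4O6 (potassium sodium tartrate)
Reagents that add atoms: none
Why: Half-reduction of an α-silyloxy ester by i-Bu2AlH, whose tetrahedral aluminium hemiacetal is stable at −78 °C and releases the aldehyde only on work-up; the β,γ-unsaturated aldehyde is used at once.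

Step 10
Reactants: 16 (2RS,3Z,5S)-3-[(tert-butyldiphenylsilyloxy)methyl]-5-(4-methoxybenzyloxy)-7-methyl-2-(triethylsilyloxy)octa-3,6-dienal
Product: 18 (1RS,4R,5R,6R)-2-[(tert-butyldiphenylsilyloxy)methyl]-4-(4-methoxybenzyloxy)-5-(prop-1-en-2-yl)-1-(triethylsilyloxy)cyclohex-2-en-6-ol, via aluminium alkoxide 17 (not isolated)
Conditions: Me2AlCl (1.5 equiv), CH2Cl2, −78 to −40 °C; aq KNaC4H4O6
Reagents that add atoms: none
Why: Me2AlCl activates the C6 aldehyde, C5 of the C5=C8 alkene bonds to C6 while a hydrogen of the C8 methyl group trans to C4 passes to the carbonyl oxygen through a closed six-centre array, and the resulting alcohol–aluminium complex loses methane to give alkoxide 17; the closest known reaction is the Lewis-acid-promoted type 1 carbonyl-ene cyclisation of citronellal to isopulegol. The single ring closes as a six-membered half-chair that contains the Z C2=C3 bond, exo with respect to the C=O bond and with the ene alkene left exocyclic as the isopropenyl group. C6 is set by the aluminium-bound oxygen taking the pseudoequatorial site next to the pseudoequatorial C5=C8 unit, which gives the 5,6-trans relationship. C5 is set by C4: the C4–H bond must eclipse the C5=C8 bond to avoid allylic 1,3-strain with the C8 methyl group cis to C4, so the OPMB group lies pseudoequatorial and anti to the forming bond and the aldehyde adds to the face of C5 opposite O4 (4,5-trans, hence the C4 inversion in step 14). The step needs this face selectivity, secured by the Z-methyl/C4 interaction, and it needs ene closure to outrun ionisation of the doubly allylic ether and conjugation of the β,γ-unsaturated aldehyde, for which the proton-scavenging Me2AlCl at low temperature and the high enophilicity of an α-silyloxy aldehyde are relied on. Both C1 epimers pass through the same C4-controlled half-chair and should give the same C5/C6 configuration.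

Step 11
Reactants: 18 (1RS,4R,5R,6R)-2-[(tert-butyldiphenylsilyloxy)methyl]-4-(4-methoxybenzyloxy)-5-(prop-1-en-2-yl)-1-(triethylsilyloxy)cyclohex-2-en-6-ol
Product: 19 (1RS,4R,5R,6R)-2-[(tert-butyldiphenylsilyloxy)methyl]-5-isopropyl-4-(4-methoxybenzyloxy)-1-(triethylsilyloxy)cyclohex-2-en-6-ol
Conditions: H2 (1 atm), RhCl(PPh3)3 (10 mol %), benzene–EtOH, rt
Reagents that add atoms: none
Why: Homogeneous hydrogenation with RhCl(PPh3)3 reduces the 1,1-disubstituted isopropenyl alkene much faster than the trisubstituted, allylically oxygenated ring alkene and does not hydrogenolyse benzylic or allylic C–O bonds; no stereocentre is touched.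

Step 12
Reactants: 19 (1RS,4R,5R,6R)-2-[(tert-butyldiphenylsilyloxy)methyl]-5-isopropyl-4-(4-methoxybenzyloxy)-1-(triethylsilyloxy)cyclohex-2-en-6-ol; 20 tigloyl chloride [(E)-2-methylbut-2-enoyl chloride]
Product: 21 (1RS,4R,5S,6R)-2-[(tert-butyldiphenylsilyloxy)methyl]-5-isopropyl-4-(4-methoxybenzyloxy)-1-(triethylsilyloxy)cyclohex-2-en-6-yl (E)-2-methylbut-2-enoate
Conditions: pyridine, DMAP, CH2Cl2, 0 to 40 °C
Reagents that add atoms: none
Why: DMAP-catalysed acylation of the only free hydroxyl (O6) with retention at C6; the tiglate is the stable E isomer so its geometry is not at risk, and amine (not alkoxide) conditions should not move the neighbouring TES group.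

Step 13
Reactants: 21 (1RS,4R,5S,6R)-2-[(tert-butyldiphenylsilyloxy)methyl]-5-isopropyl-4-(4-methoxybenzyloxy)-1-(triethylsilyloxy)cyclohex-2-en-6-yl (E)-2-methylbut-2-enoate
Product: 22 (1RS,4R,5S,6R)-2-[(tert-butyldiphenylsilyloxy)methyl]-4-hydroxy-5-isopropyl-1-(triethylsilyloxy)cyclohex-2-en-6-yl (E)-2-methylbut-2-enoate
Conditions: DDQ, CH2Cl2–pH 7 phosphate buffer, 0 °C
Reagents that add atoms: none
Why: Oxidative cleavage of the electron-rich 4-methoxybenzyl ether by DDQ (hydride abstraction, then hydrolysis of the oxocarbenium ion) leaves the silyl ethers and the enoate untouched.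

Step 14
Reactants: 22 (1RS,4R,5S,6R)-2-[(tert-butyldiphenylsilyloxy)methyl]-4-hydroxy-5-isopropyl-1-(triethylsilyloxy)cyclohex-2-en-6-yl (E)-2-methylbut-2-enoate; 23 angelic acid [(Z)-2-methylbut-2-enoic acid]
Product: 25 (1RS,4S,5S,6R)-4-[(Z)-2-methylbut-2-enoyloxy]-2-[(tert-butyldiphenylsilyloxy)methyl]-5-isopropyl-1-(triethylsilyloxy)cyclohex-2-en-6-yl (E)-2-methylbut-2-enoate, via alkoxyphosphonium angelate 24 (not isolated)
Conditions: PPh3, DIAD, toluene, 0 °C to rt
Reagents that add atoms: none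
Why: Mitsunobu esterification, in which angelate displaces the C4 alkoxyphosphonium group by SN2 with inversion (the O6 ester lies on the same face as the leaving group and cannot participate, and SN2′ attack at fully substituted C2 is blocked), sets the 4,5-cis relationship of the target; the neutral conditions without acyl-transfer catalyst should keep the Z geometry of the angelate.

Step 15
Reactants: 25 (1RS,4S,5S,6R)-4-[(Z)-2-methylbut-2-enoyloxy]-2-[(tert-butyldiphenylsilyloxy)methyl]-5-isopropyl-1-(triethylsilyloxy)cyclohex-2-en-6-yl (E)-2-methylbut-2-enoate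
Product: 26 (1RS,4S,5S,6R)-4-[(Z)-2-methylbut-2-enoyloxy]-2-[(tert-butyldiphenylsilyloxy)methyl]-1-hydroxy-5-isopropylcyclohex-2-en-6-yl (E)-2-methylbut-2-enoate
Conditions: HF·pyridine, pyridine, THF, 0 °C
Reagents that add atoms: none
Why: Buffered HF·pyridine cleaves the secondary TES ether much faster than the primary TBDPS ether and is not basic enough to cause acyl migration.

Step 16
Reactants: 26 (1RS,4S,5S,6R)-4-[(Z)-2-methylbut-2-enoyloxy]-2-[(tert-butyldiphenylsilyloxy)methyl]-1-hydroxy-5-isopropylcyclohex-2-en-6-yl (E)-2-methylbut-2-enoate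
Product: 27 (4S,5S,6R)-4-[(Z)-2-methylbut-2-enoyloxy]-2-[(tert-butyldiphenylsilyloxy)methyl]-5-isopropyl-6-[(E)-2-methylbut-2-enoyloxy]cyclohex-2-en-1-one
Conditions: Dess–Martin periodinane, pyridine, CH2Cl2, 0 °C to rt
Reagents that add atoms: none
Why: Dess–Martin oxidation of the allylic C1 alcohol converges both C1 epimers on the enone under near-neutral conditions that should neither epimerise C6 nor eliminate the C4 ester.

Step 17
Reactants: 27 (4S,5S,6R)-4-[(Z)-2-methylbut-2-enoyloxy]-2-[(tert-butyldiphenylsilyloxy)methyl]-5-isopropyl-6-[(E)-2-methylbut-2-enoyloxy]cyclohex-2-en-1-one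
Product: 28 (4S,5S,6R)-4-[(Z)-2-methylbut-2-enoyloxy]-2-(hydroxymethyl)-5-isopropyl-6-[(E)-2-methylbut-2-enoyloxy]cyclohex-2-en-1-one (target)
Conditions: HF·pyridine, THF, 0 °C to rt
Reagents that add atoms: none
Why: Acidic fluoride cleaves the primary allylic Si–O bond without the basic conditions that would endanger the γ-acyloxy enone and the α-acyloxy ketone.

**Compound list**

1 | prop-2-yn-1-ol | C#CCO | starting material
2 | tert-butyl(diphenyl)(prop-2-yn-1-yloxy)silane | C#CCO[Si](c1ccccc1)(c1ccccc1)C(C)(C)C | intermediate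
3 | 3-methylbut-2-enal | CC(C)=CC=O | starting material
4 | [3-(tert-butyldiphenylsilyloxy)prop-1-yn-1-yl]lithium | [Li]C#CCO[Si](c1ccccc1)(c1ccccc1)C(C)(C)C | intermediate (not isolated)
5 | rac-1-(tert-butyldiphenylsilyloxy)-6-methylhept-5-en-2-yn-4-ol | CC(C)=CC(O)C#CCO[Si](c1ccccc1)(c1ccccc1)C(C)(C)C | intermediate
6 | 1-(tert-butyldiphenylsilyloxy)-6-methylhept-5-en-2-yn-4-one | CC(C)=CC(=O)C#CCO[Si](c1ccccc1)(c1ccccc1)C(C)(C)C | intermediate
7 | (S)-1-(tert-butyldiphenylsilyloxy)-6-methylhept-5-en-2-yn-4-ol | CC(C)=C[C@H](O)C#CCO[Si](c1ccccc1)(c1ccccc1)C(C)(C)C | intermediate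
8 | sodium cyclic alkenylalanate (five-membered O–Al–C2=C3–C4 ring, two 2-methoxyethoxy groups on Al) | CC(C)=C[C@H]1C=C(CO[Si](c2ccccc2)(c2ccccc2)C(C)(C)C)[Al-](OCCOC)(OCCOC)O1.[Na+] | intermediate (not isolated)
9 | (2Z,4S)-1-(tert-butyldiphenylsilyloxy)-2-iodo-6-methylhepta-2,5-dien-4-ol | CC(C)=C[C@H](O)/C=C(\I)CO[Si](c1ccccc1)(c1ccccc1)C(C)(C)C | intermediate
10 | tert-butyl{[(2Z,4S)-2-iodo-4-(4-methoxybenzyloxy)-6-methylhepta-2,5-dien-1-yl]oxy}diphenylsilane | CC(C)=C[C@H](OCc1ccc(OC)cc1)/C=C(\I)CO[Si](c1ccccc1)(c1ccccc1)C(C)(C)C | intermediate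
11 | ethyl glyoxylate | CCOC(=O)C=O | starting material
12 | alkenylmagnesium chloride from 10 (Mg in place of I, geometry kept) | CC(C)=C[C@H](OCc1ccc(OC)cc1)/C=C(\[Mg]Cl)CO[Si](c1ccccc1)(c1ccccc1)C(C)(C)C | intermediate (not isolated)
13 | ethyl (2RS,3Z,5S)-3-[(tert-butyldiphenylsilyloxy)methyl]-2-hydroxy-5-(4-methoxybenzyloxy)-7-methylocta-3,6-dienoate | CCOC(=O)C(O)/C(CO[Si](c1ccccc1)(c1ccccc1)C(C)(C)C)=C\[C@@H](OCc1ccc(OC)cc1)C=C(C)C | intermediate
14 | ethyl (2RS,3Z,5S)-3-[(tert-butyldiphenylsilyloxy)methyl]-5-(4-methoxybenzyloxy)-7-methyl-2-(triethylsilyloxy)octa-3,6-dienoate | CCOC(=O)C(O[Si](CC)(CC)CC)/C(CO[Si](c1ccccc1)(c1ccccc1)C(C)(C)C)=C\[C@@H](OCc1ccc(OC)cc1)C=C(C)C | intermediate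
15 | diisobutylaluminium hemiacetal of 14 | CCOC(O[Al](CC(C)C)CC(C)C)C(O[Si](CC)(CC)CC)/C(CO[Si](c1ccccc1)(c1ccccc1)C(C)(C)C)=C\[C@@H](OCc1ccc(OC)cc1)C=C(C)C | intermediate (not isolated)
16 | (2RS,3Z,5S)-3-[(tert-butyldiphenylsilyloxy)methyl]-5-(4-methoxybenzyloxy)-7-methyl-2-(triethylsilyloxy)octa-3,6-dienal | O=CC(O[Si](CC)(CC)CC)/C(CO[Si](c1ccccc1)(c1ccccc1)C(C)(C)C)=C\[C@@H](OCc1ccc(OC)cc1)C=C(C)C | intermediate (ene precursor)
17 | chloro(methyl)aluminium alkoxide of 18 | COc1ccc(CO[C@@H]2C=C(CO[Si](c3ccccc3)(c3ccccc3)C(C)(C)C)C(O[Si](CC)(CC)CC)[C@H](O[Al](C)Cl)[C@H]2C(C)=C)cc1 | intermediate (not isolated)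
18 | (1RS,4R,5R,6R)-2-[(tert-butyldiphenylsilyloxy)methyl]-4-(4-methoxybenzyloxy)-5-(prop-1-en-2-yl)-1-(triethylsilyloxy)cyclohex-2-en-6-ol (4,5-trans, 5,6-trans) | COc1ccc(CO[C@@H]2C=C(CO[Si](c3ccccc3)(c3ccccc3)C(C)(C)C)C(O[Si](CC)(CC)CC)[C@H](O)[C@H]2C(C)=C)cc1 | intermediate (ene product)
19 | (1RS,4R,5R,6R)-2-[(tert-butyldiphenylsilyloxy)methyl]-5-isopropyl-4-(4-methoxybenzyloxy)-1-(triethylsilyloxy)cyclohex-2-en-6-ol | COc1ccc(CO[C@@H]2C=C(CO[Si](c3ccccc3)(c3ccccc3)C(C)(C)C)C(O[Si](CC)(CC)CC)[C@H](O)[C@H]2C(C)C)cc1 | intermediate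
20 | tigloyl chloride [(E)-2-methylbut-2-enoyl chloride] | C/C=C(\C)C(Cl)=O | starting material
21 | (1RS,4R,5S,6R)-2-[(tert-butyldiphenylsilyloxy)methyl]-5-isopropyl-4-(4-methoxybenzyloxy)-1-(triethylsilyloxy)cyclohex-2-en-6-yl (E)-2-methylbut-2-enoate | COc1ccc(CO[C@@H]2C=C(CO[Si](c3ccccc3)(c3ccccc3)C(C)(C)C)C(O[Si](CC)(CC)CC)[C@H](OC(=O)/C(C)=C/C)[C@H]2C(C)C)cc1 | intermediate
22 | (1RS,4R,5S,6R)-2-[(tert-butyldiphenylsilyloxy)methyl]-4-hydroxy-5-isopropyl-1-(triethylsilyloxy)cyclohex-2-en-6-yl (E)-2-methylbut-2-enoate | O[C@@H]1C=C(CO[Si](c2ccccc2)(c2ccccc2)C(C)(C)C)C(O[Si](CC)(CC)CC)[C@H](OC(=O)/C(C)=C/C)[C@H]1C(C)C | intermediate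
23 | angelic acid [(Z)-2-methylbut-2-enoic acid] | C/C=C(/C)C(=O)O | starting material
24 | C4 alkoxytriphenylphosphonium angelate of 22 (C4 configuration retained) | C/C=C(/C)C(=O)[O-].c1ccc(cc1)[P+](c1ccccc1)(c1ccccc1)O[C@@H]1C=C(CO[Si](c2ccccc2)(c2ccccc2)C(C)(C)C)C(O[Si](CC)(CC)CC)[C@H](OC(=O)/C(C)=C/C)[C@H]1C(C)C | intermediate (not isolated)
25 | (1RS,4S,5S,6R)-4-[(Z)-2-methylbut-2-enoyloxy]-2-[(tert-butyldiphenylsilyloxy)methyl]-5-isopropyl-1-(triethylsilyloxy)cyclohex-2-en-6-yl (E)-2-methylbut-2-enoate | C/C=C(/C)C(=O)O[C@H]1C=C(CO[Si](c2ccccc2)(c2ccccc2)C(C)(C)C)C(O[Si](CC)(CC)CC)[C@H](OC(=O)/C(C)=C/C)[C@H]1C(C)C | intermediate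
26 | (1RS,4S,5S,6R)-4-[(Z)-2-methylbut-2-enoyloxy]-2-[(tert-butyldiphenylsilyloxy)methyl]-1-hydroxy-5-isopropylcyclohex-2-en-6-yl (E)-2-methylbut-2-enoate | C/C=C(/C)C(=O)O[C@H]1C=C(CO[Si](c2ccccc2)(c2ccccc2)C(C)(C)C)C(O)[C@H](OC(=O)/C(C)=C/C)[C@H]1C(C)C | intermediate
27 | (4S,5S,6R)-4-[(Z)-2-methylbut-2-enoyloxy]-2-[(tert-butyldiphenylsilyloxy)methyl]-5-isopropyl-6-[(E)-2-methylbut-2-enoyloxy]cyclohex-2-en-1-one | C/C=C(/C)C(=O)O[C@H]1C=C(CO[Si](c2ccccc2)(c2ccccc2)C(C)(C)C)C(=O)[C@H](OC(=O)/C(C)=C/C)[C@H]1C(C)C | intermediate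
28 | (4S,5S,6R)-4-[(Z)-2-methylbut-2-enoyloxy]-2-(hydroxymethyl)-5-isopropyl-6-[(E)-2-methylbut-2-enoyloxy]cyclohex-2-en-1-one | C/C=C(/C)C(=O)O[C@H]1C=C(CO)C(=O)[C@H](OC(=O)/C(C)=C/C)[C@H]1C(C)C | target

**Step count and risks**

Total steps: 17. Longest linear sequence: 17 steps (1 to 28).

Steps most likely to fail:

1. Step 10 (ene ring closure). Hydrogen transfer from the C8 methyl group may not keep pace with C5–C6 bond formation in the strained half-chair (the anti C4–O bond lowers the nucleophilicity of the alkene), so that the open zwitterion loses a proton unselectively, or the doubly allylic ether ionises before closure. Fallback, from 16: MeAlCl2, CH2Cl2, −78 °C is expected to end the same C5–C6 closure by chloride capture at C8 (Prins cyclisation), giving the tertiary chloride (1RS,4R,5R,6R)-5-(2-chloropropan-2-yl) analogue of 19, F1. Bu3SnH, AIBN, toluene, 80 °C then replaces chlorine by hydrogen and the route is rejoined at 19, steps 10 and 11 being bypassed.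

2. Step 14 (Mitsunobu inversion at C4). Displacement at the hindered allylic C4, on the face shared with the C5 isopropyl group, may be slower than loss of the oxyphosphonium group by elimination to a diene, or may pass through an allyl cation with partial retention. Fallback, from 22: Dess–Martin oxidation gives the C4 enone F2. LiBH(s-Bu)3, THF, −78 °C should add hydride from the face opposite the C5 isopropyl group to give the C4-epimeric alcohol (hydroxyl cis to isopropyl) F3. F3 is acylated with angelic 2,4,6-trichlorobenzoic anhydride F4 (preformed from 23, 2,4,6-trichlorobenzoyl chloride and Et3N in toluene, used at 80 °C without DMAP so that the Z geometry is kept; Yamaguchi-type esterification), which rejoins the route at 25.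

3. Step 7 (C1–C2 bond). The alkenylmagnesium species may expel the C7 silyloxide to give an allene, the iodine–magnesium exchange may stall, or the glyoxylate may add twice. Fallback, from 10: Nozaki–Hiyama–Kishi coupling with (tert-butyldimethylsilyloxy)acetaldehyde (CrCl2, NiCl2 cat., DMF, rt) gives the C1 alcohol carrying C6 as CH2OTBS, F5. HF·pyridine/pyridine, THF, 0 °C removes the primary TBS group to give the 1,2-diol F6. Et3SiCl, imidazole gives the bis(triethylsilyl) ether F7. Swern oxidation ((COCl)2, DMSO, CH2Cl2, −78 to −30 °C; Et3N), which converts a primary TES ether directly into the aldehyde and leaves the secondary one, rejoins the route at 16.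

Further compounds
F1 | step 10 | (1RS,4R,5R,6R)-2-[(tert-butyldiphenylsilyloxy)methyl]-5-(2-chloropropan-2-yl)-4-(4-methoxybenzyloxy)-1-(triethylsilyloxy)cyclohex-2-en-6-ol | COc1ccc(CO[C@@H]2C=C(CO[Si](c3ccccc3)(c3ccccc3)C(C)(C)C)C(O[Si](CC)(CC)CC)[C@H](O)[C@H]2C(C)(C)Cl)cc1
F2 | step 14 | (1RS,5R,6R)-2-[(tert-butyldiphenylsilyloxy)methyl]-5-isopropyl-4-oxo-1-(triethylsilyloxy)cyclohex-2-en-6-yl (E)-2-methylbut-2-enoate | O=C1C=C(CO[Si](c2ccccc2)(c2ccccc2)C(C)(C)C)C(O[Si](CC)(CC)CC)[C@H](OC(=O)/C(C)=C/C)[C@H]1C(C)C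
F3 | step 14 | (1RS,4S,5S,6R)-2-[(tert-butyldiphenylsilyloxy)methyl]-4-hydroxy-5-isopropyl-1-(triethylsilyloxy)cyclohex-2-en-6-yl (E)-2-methylbut-2-enoate (C4 epimer of 22) | O[C@H]1C=C(CO[Si](c2ccccc2)(c2ccccc2)C(C)(C)C)C(O[Si](CC)(CC)CC)[C@H](OC(=O)/C(C)=C/C)[C@H]1C(C)C
F4 | step 14 | (Z)-2-methylbut-2-enoic 2,4,6-trichlorobenzoic anhydride | C/C=C(/C)C(=O)OC(=O)c1c(Cl)cc(Cl)cc1Cl
F5 | step 7 | (2RS,3Z,5S)-1-(tert-butyldimethylsilyloxy)-3-[(tert-butyldiphenylsilyloxy)methyl]-5-(4-methoxybenzyloxy)-7-methylocta-3,6-dien-2-ol | OC(CO[Si](C)(C)C(C)(C)C)/C(CO[Si](c1ccccc1)(c1ccccc1)C(C)(C)C)=C\[C@@H](OCc1ccc(OC)cc1)C=C(C)C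
F6 | step 7 | (2RS,3Z,5S)-3-[(tert-butyldiphenylsilyloxy)methyl]-5-(4-methoxybenzyloxy)-7-methylocta-3,6-diene-1,2-diol | OCC(O)/C(CO[Si](c1ccccc1)(c1ccccc1)C(C)(C)C)=C\[C@@H](OCc1ccc(OC)cc1)C=C(C)C
F7 | step 7 | (2RS,3Z,5S)-3-[(tert-butyldiphenylsilyloxy)methyl]-5-(4-methoxybenzyloxy)-7-methyl-1,2-bis(triethylsilyloxy)octa-3,6-diene | CC[Si](CC)(CC)OCC(O[Si](CC)(CC)CC)/C(CO[Si](c1ccccc1)(c1ccccc1)C(C)(C)C)=C\[C@@H](OCc1ccc(OC)cc1)C=C(C)C
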